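The benzene ring is traced back to the 4-pyranone ring of kojic acid. Arene C1 with its CH2N arm, C3–O and C4–O correspond to pyranone C2 with its CH2 group, the C4 carbonyl and C5–O, and the pyranone ring oxygen O1 occupies the position that arene C6 takes in the target. In one operation nitromethane and base exchange O1 for the nitromethane carbon, forming C6–C1 and C6–C5 and closing the benzene ring as a 4-nitrophenol whose nitro group marks the later C6 bromine. The precursor is 5-methoxy-2-[(2-oxopyrrolidin-1-yl)methyl]-4H-pyran-4-one, made from kojic acid by O-methylation, chlorination and N-alkylation of pyrrolidin-2-one.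

Key step: step 4

Remark 1: arene carbons are numbered as in the target throughout (C1 carries the CH2N arm, then C2 Br, C3 OH, C4 OH, C5 Br, C6 Br), and compound names use this numbering.

Remark 2: the phenol set free in step 4 first directs the C2 bromination and is then capped as a second methyl ether before the nitro group is reduced. A free 4-aminophenol would be oxidised to a quinone imine by brominating agents and would form a quinone diazide on diazotisation. The last step removes both methyl groups together, so no separate deprotection is added.

Step 1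
Reactants: 1 kojic acid
Product: 2 2-(hydroxymethyl)-5-methoxy-4H-pyran-4-one
Conditions: Me2SO4 (1.1 equiv), KOH (1.1 equiv), H2O, 10–20 °C
Reagents that add atoms: dimethyl sulfate, COS(=O)(=O)OC
Why: Williamson-type O-methylation, in which aqueous KOH ionises only the acidic enolic 5-hydroxyl, so this oxygen is methylated and the primary alcohol is left free.

Step 2
Reactants: 2 2-(hydroxymethyl)-5-methoxy-4H-pyran-4-one
Product: 3 2-(chloromethyl)-5-methoxy-4H-pyran-4-one
Conditions: SOCl2 (1.5 equiv), CH2Cl2, 0 °C → rt
Reagents that add atoms: thionyl chloride, O=S(Cl)Cl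
Why: Deoxychlorination of a primary, allyl-type alcohol through its chlorosulfite ester, to which the pyranone ring and the methyl ether are inert.

Step 3
Reactants: 3 2-(chloromethyl)-5-methoxy-4H-pyran-4-one; 4 pyrrolidin-2-one
Product: 6 5-methoxy-2-[(2-oxopyrrolidin-1-yl)methyl]-4H-pyran-4-one, via sodium 2-oxopyrrolidin-1-ide 5 (not isolated)
Conditions: 4 (1.1 equiv), NaH (1.0 equiv), DMF/THF, 0 °C; then 3, 0 °C → rt
Reagents that add atoms: none
Why: N-alkylation of a lactam anion by SN2 displacement at a primary chloride that the pyranone C2=C3 bond activates like an allyl chloride; the sodium salt in a dipolar aprotic solvent should react at nitrogen, and the slight excess of lactam leaves no free hydride.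

Step 4
Reactants: 6 5-methoxy-2-[(2-oxopyrrolidin-1-yl)methyl]-4H-pyran-4-one; 7 nitromethane
Product: 8 1-(3-hydroxy-4-methoxy-6-nitrobenzyl)pyrrolidin-2-one
Conditions: MeNO2 (8 equiv), KOt-Bu (4 equiv), t-BuOH, rt → 80 °C; then 1 M HCl
Reagents that add atoms: none
Why: Potassium nitronate adds in conjugate fashion to an alpha carbon of the vinylogous ester (pyranone C6 or C2), the adduct, a 2H-pyran-4-olate, opens by beta-elimination of the ring oxygen to an acyclic 1,3-dicarbonyl enolate, and the nitronate carbon then attacks the carbonyl group set free at the other alpha carbon; loss of water and tautomerisation should give the 4-nitrophenolate, which is protonated on work-up. The closest known reaction is the conversion of 2,6-dialkyl-4-pyranones into 3,5-dialkyl-4-nitrophenols, and of pyrylium salts into nitroarenes, with nitromethane and an alkoxide base; the present pyranone differs only in its unsubstituted alpha carbon and its 5-alkoxy group. The benzene ring closes by a 6-exo-trig intramolecular nitro-aldol (Henry) addition, which makes the second of the two new bonds (arene C6–C1 or C6–C5, depending on which alpha carbon was attacked first). No stereocenter remains in the product. Regiocontrol is not needed, because first attack at either alpha carbon places the nitro-bearing carbon between the two former alpha carbons; what is needed is ring attack in preference to deprotonation of the N–CH2 group, and this is secured by keeping nitromethane in excess over KOt-Bu so that the medium is buffered at the basicity of the nitronate. The methoxy group should survive because it sits on an sp2 carbon from which it cannot be eliminated on the way to the arene, and the lactam carries no acidic N–H.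

Step 5
Reactants: 8 1-(3-hydroxy-4-methoxy-6-nitrobenzyl)pyrrolidin-2-one
Product: 9 1-(2-bromo-3-hydroxy-4-methoxy-6-nitrobenzyl)pyrrolidin-2-one
Conditions: Br2 (1.05 equiv), AcOH, rt
Reagents that add atoms: bromine, BrBr
Why: Electrophilic aromatic bromination in which the free phenol directs to its only open ortho position C2 (its para position C6 carries the nitro group), while C5 is deactivated by the adjacent nitro group.

Step 6
Reactants: 9 1-(2-bromo-3-hydroxy-4-methoxy-6-nitrobenzyl)pyrrolidin-2-one
Product: 10 1-(2-bromo-3,4-dimethoxy-6-nitrobenzyl)pyrrolidin-2-one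
Conditions: MeI (1.5 equiv), K2CO3 (2 equiv), DMF, 40 °C
Reagents that add atoms: iodomethane, CI
Why: Williamson O-methylation of an acidic nitrophenol with a mild carbonate base, which touches neither the lactam nor the aryl bromide.

Step 7
Reactants: 10 1-(2-bromo-3,4-dimethoxy-6-nitrobenzyl)pyrrolidin-2-one
Product: 11 1-(6-amino-2-bromo-3,4-dimethoxybenzyl)pyrrolidin-2-one
Conditions: H2 (1 atm), sulfided 5% Pt/C, EtOAc/EtOH, rt
Reagents that add atoms: none
Why: Catalytic hydrogenation of a nitroarene over sulfided platinum on carbon, a catalyst that spares aryl bromides; the neutral medium at room temperature gives the new amine no help to cyclodehydrate onto the lactam carbonyl.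

Step 8
Reactants: 11 1-(6-amino-2-bromo-3,4-dimethoxybenzyl)pyrrolidin-2-one
Product: 12 1-(6-amino-2,5-dibromo-3,4-dimethoxybenzyl)pyrrolidin-2-one
Conditions: NBS (1.0 equiv), MeCN, 0 °C
Reagents that add atoms: N-bromosuccinimide, O=C1CCC(=O)N1Br
Why: Electrophilic bromination of an aniline at C5, the only free ring carbon, which is ortho both to the amino group and to the C4 methoxy group, so one equivalent of a mild bromine source should suffice.

Step 9
Reactants: 12 1-(6-amino-2,5-dibromo-3,4-dimethoxybenzyl)pyrrolidin-2-one
Product: 14 1-(2,5,6-tribromo-3,4-dimethoxybenzyl)pyrrolidin-2-one, via arenediazonium bromide 13 (not isolated)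
Conditions: NaNO2 (1.1 equiv), 48% aq. HBr, MeCN, 0 °C; then CuBr (1.2 equiv), 48% aq. HBr, 0 → 60 °C
Reagents that add atoms: hydrobromic acid, Br (source of the C6 bromine, handed on by CuBr, Br[Cu]); sodium nitrite, [Na+].[O-]N=O (supplies the outer nitrogen of 13 only, lost as N2)
Why: Sandmeyer reaction, in which diazotisation in strong acid and copper-mediated bromide transfer to the aryl radical replace the C6 amino group by bromine; hydrobromic acid as the only acid excludes halogen scrambling, and the low pH suppresses attack of the benzylic carbon or the lactam on the diazonium group.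

Step 10
Reactants: 14 1-(2,5,6-tribromo-3,4-dimethoxybenzyl)pyrrolidin-2-one
Product: 15 1-(2,5,6-tribromo-3,4-dihydroxybenzyl)pyrrolidin-2-one
Conditions: BBr3 (5 equiv), CH2Cl2, −78 °C → rt; then MeOH, H2O
Reagents that add atoms: none
Why: Lewis acid cleavage of both aryl methyl ethers with BBr3, used in excess because the lactam carbonyl binds one equivalent; aryl bromides and the N-benzyl lactam are stable to the reagent.

Compound list
1 | kojic acid, 5-hydroxy-2-(hydroxymethyl)-4H-pyran-4-one | OCC1=CC(=O)C(O)=CO1 | starting material
2 | 2-(hydroxymethyl)-5-methoxy-4H-pyran-4-one | OCC1=CC(=O)C(OC)=CO1 | intermediate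
3 | 2-(chloromethyl)-5-methoxy-4H-pyran-4-one | ClCC1=CC(=O)C(OC)=CO1 | intermediate
4 | pyrrolidin-2-one | O=C1CCCN1 | starting material
5 | sodium 2-oxopyrrolidin-1-ide | O=C1CCC[N-]1.[Na+] | intermediate
6 | 5-methoxy-2-[(2-oxopyrrolidin-1-yl)methyl]-4H-pyran-4-one | O=C1CCCN1CC1=CC(=O)C(OC)=CO1 | intermediate
7 | nitromethane | C[N+](=O)[O-] | starting material
8 | 1-(3-hydroxy-4-methoxy-6-nitrobenzyl)pyrrolidin-2-one (systematic locants: 5-hydroxy-4-methoxy-2-nitrobenzyl) | O=C1CCCN1Cc1cc(O)c(OC)cc1[N+](=O)[O-] | intermediate
9 | 1-(2-bromo-3-hydroxy-4-methoxy-6-nitrobenzyl)pyrrolidin-2-one | O=C1CCCN1Cc1c(Br)c(O)c(OC)cc1[N+](=O)[O-] | intermediate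
10 | 1-(2-bromo-3,4-dimethoxy-6-nitrobenzyl)pyrrolidin-2-one | O=C1CCCN1Cc1c(Br)c(OC)c(OC)cc1[N+](=O)[O-] | intermediate
11 | 1-(6-amino-2-bromo-3,4-dimethoxybenzyl)pyrrolidin-2-one | O=C1CCCN1Cc1c(Br)c(OC)c(OC)cc1N | intermediate
12 | 1-(6-amino-2,5-dibromo-3,4-dimethoxybenzyl)pyrrolidin-2-one | O=C1CCCN1Cc1c(Br)c(OC)c(OC)c(Br)c1N | intermediate
13 | 3,6-dibromo-4,5-dimethoxy-2-[(2-oxopyrrolidin-1-yl)methyl]benzenediazonium bromide | O=C1CCCN1Cc1c(Br)c(OC)c(OC)c(Br)c1[N+]#N.[Br-] | intermediate
14 | 1-(2,5,6-tribromo-3,4-dimethoxybenzyl)pyrrolidin-2-one | O=C1CCCN1Cc1c(Br)c(OC)c(OC)c(Br)c1Br | intermediate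
15 | 1-(2,5,6-tribromo-3,4-dihydroxybenzyl)pyrrolidin-2-one (systematic locants: 2,3,6-tribromo-4,5-dihydroxybenzyl) | O=C1CCCN1Cc1c(Br)c(O)c(O)c(Br)c1Br | target

Total step count: 10
Longest linear sequence: 10 steps (kojic acid 1 to target 15)

Steps most likely to fail

Step 4. The pyranone has an unsubstituted alpha carbon and a 5-alkoxy group, so the open-chain intermediate may fail to reclose and instead add a second nitronate or oligomerise. Alkoxide may also open the ring without carbon incorporation, and nitromethane may condense with itself faster than it adds. The fallback gives up the ring transformation and uses a preformed arene. It sets out from pyrrolidin-2-one 4, whose sodium salt 5 (NaH, DMF, 0 °C) is N-alkylated with commercial 4,5-dimethoxy-2-nitrobenzyl bromide F1 to give 1-(4,5-dimethoxy-2-nitrobenzyl)pyrrolidin-2-one F2 (route numbering: 3,4-dimethoxy-6-nitro). The C3 methoxy group, which is para to the nitro group, is then cleaved selectively by chloride (LiCl, DMF, 140 °C; SN2 at the methyl group, with the 4-nitrophenolate as leaving group). This returns to the route at 8.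

Step 9. The aryl radical may be diverted by 1,5-hydrogen transfer from the lactam N–CH2 group before bromide transfer. The diazonium ion may be hydrolysed to the phenol or couple intramolecularly with the benzylic carbon. The amine may also cyclodehydrate onto the lactam carbonyl in the acid before it is diazotised. The fallback makes the C6–Br bond by electrophilic substitution instead. It sets out from 12, which is diazotised as before to 13 and reduced with H3PO2 (0 °C → rt) to 1-(2,5-dibromo-3,4-dimethoxybenzyl)pyrrolidin-2-one F3; a translocated radical is reduced to the same compound. Bromination of the single free carbon C6, which is para to the C3 methoxy group (Br2, NaOAc, AcOH, 50 °C), comes back to the route at 14.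

Step 3. The lactam anion may deprotonate the acidic chloromethyl group, add to the pyranone ring in conjugate fashion, or be alkylated at oxygen. The fallback builds the lactam on the nitrogen without strong base. It sets out from 2, which is oxidised (MnO2, CHCl3, reflux) to 5-methoxy-4-oxo-4H-pyran-2-carbaldehyde F4. Reductive amination with methyl 4-aminobutanoate hydrochloride F5 (Et3N, NaBH(OAc)3, ClCH2CH2Cl, rt) should give methyl 4-{[(5-methoxy-4-oxo-4H-pyran-2-yl)methyl]amino}butanoate F6. This closes to the lactam on warming (toluene, cat. AcOH, 80 °C) and comes back to the route at 6.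

Further compounds
F1 | step 4 | 4,5-dimethoxy-2-nitrobenzyl bromide | BrCc1cc(OC)c(OC)cc1[N+](=O)[O-]
F2 | step 4 | 1-(4,5-dimethoxy-2-nitrobenzyl)pyrrolidin-2-one | O=C1CCCN1Cc1cc(OC)c(OC)cc1[N+](=O)[O-]
F3 | step 9 | 1-(2,5-dibromo-3,4-dimethoxybenzyl)pyrrolidin-2-one | O=C1CCCN1Cc1cc(Br)c(OC)c(OC)c1Br
F4 | step 3 | 5-methoxy-4-oxo-4H-pyran-2-carbaldehyde | O=CC1=CC(=O)C(OC)=CO1
F5 | step 3 | methyl 4-aminobutanoate hydrochloride | COC(=O)CCCN.Cl
F6 | step 3 | methyl 4-{[(5-methoxy-4-oxo-4H-pyran-2-yl)methyl]amino}butanoate | COC(=O)CCCNCC1=CC(=O)C(OC)=CO1
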